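Decide first which charge you will let run out: that choice comes down to one number.

| setting | maple | oak | cedar | flask |
|---|---|---|---|---|
| substrate | 0.039 M | 0.062 M | 0.028 M | 0.028 M |
| activator | 0.0308 M (fed, over 80 min) | 0.0308 M (fed, over 80 min) | 0.015 M (fed, over 80 min) | 0.0308 M (fed, over 80 min) |
| remark | run made earlier | run made earlier | run made earlier |  |
| time |  |  |  | 8.0 d |

- maple (time / d: ring / %, substrate / %): 0.104: 21.9, 19.8; 0.250: 38.3, 9.1; 0.625: 34.4, 5.3; 1.67: 30.9, 4.9; 4.00: 30.5, 5.0; 10.0: 30.9, 5.4
- oak (time / d: ring / %, substrate / %): 0.104: 14.9, 34.7; 0.250: 20.9, 26.9; 0.625: 17.5, 26.3; 1.67: 15.4, 26.8; 4.00: 16.2, 27.0; 10.0: 15.0, 26.6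
- cedar (time / d: ring / %, substrate / %): 0.104: 14.7, 43.6; 0.333: 26.1, 30.9; 1.04: 20.1, 30.5; 3.00: 20.1, 30.5; 10.0: 20.2, 31.2

(scatter of a reading: 0.3 percentage points)

- time, not beyond 8.0 d, at which the flask holds most ring
- the amount of ring, in percent of the substrate charged, at that time
- the first time at which ring reaches 35%, in the same percent, in d

- a reading or a percentage of ring counts all its forms, free or not
- a reading of substrate is of its free form alone

In maple the substrate reading goes flat and ends at 5.4% of its charge, with 0.790 equivalents of activator dosed. Supposing the whole activator charge of maple has reacted by then, you read from that how much substrate each activator took, and you carry it to the flask: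

substrate used per activator, maple: 1.20

cover of the flask: 1.20 × 1.10 equivalents = 1.32

This cover, the fraction of the substrate charge that the whole activator charge can consume, stands above one. So my reckoning makes substrate the limiting reagent of the flask and leaves 24.1% of the activator.

Was one number enough? Not quite for the stop: substrate used per activator reads 1.48 in oak, at 0.497 equivalents. And not for ring: at 0.536 equivalents cedar shows a highest reading of 26.1%, while oak shows 20.9%. For the flask, then, the cover gives an estimate of the stop, not of the ring.

The forecast says “The flask has activator in excess”. It puts the most ring at 41% at 0.25 d, and the asked level at 0.15 d.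

The flask gives 49.3% at 0.319 d, above the forecast's range, and reaches the asked level at 0.140 d.

    ring ⇌ isomer of the product (K = 1.10, k = 3.20 × 10⁻⁵ s⁻¹)
    activated form → ring (k = 1.00 × 10⁻⁴ s⁻¹)
    substrate + activated form → open dimer (k = 0.00270 L mol⁻¹ s⁻¹)
    substrate + ring ⇌ idle adduct, settled at all times (K = 14.0 L mol⁻¹)
    substrate + activator → activated form (k = 0.0200 L mol⁻¹ s⁻¹)

At 8.00 d the flask holds 0% of its substrate and 18% of its activator, against the 24.1% reckoned from its cover of 1.32. The neighbour charged with 0.048 M of substrate has 0.642 equivalents, so its cover is 0.769, below one, and 23.1% of its substrate should stay. It ends with 0% of its activator and 15% of its substrate still free, and its ring peaks at 30.3%.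

The data are calculated for an exercise; scatter was added.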